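**Plan**
- Retrosynthesis: the C7 carboxyl is traced back to a C7 bromide, the O1–C2 ether bond is cut (Mitsunobu), and then C4–C5 and C3–C1′ are cut in one operation. This leaves propargyl alcohol, (3E,7E)-homofarnesylmagnesium bromide and the ortho-quinone methide of a 5-bromosalicyl alcohol.
- Feature used: the ring olefin C3=C4 of the 2,5-dihydro-1-benzoxepine (O1, C2, C3, C4, C5, C5a, C9a) holds C2 (CH2O) and C5 (benzylic CH2) cis. This is the arrangement of the oxygen-bearing and metal-bearing carbons in the five-membered magnesium chelate formed on carbomagnesiation of propargyl alcohol.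
- Forward: farnesol is homologated by one carbon to the homofarnesyl Grignard reagent (steps 1–5) and 5-bromosalicylaldehyde becomes the O-Boc salicyl alcohol (steps 6–7). The three pieces are joined in step 8 (chain first, then arene), the oxepine, the only ring formed, closes in step 9, and the bromide becomes the acid in step 10.
- Stereochemistry: there is no stereocentre. The two E chain olefins come from (2E,6E)-farnesol, and the cis ring olefin is fixed by the chelate and carried through with retention.

Key step: step 8

Remark on the chemistry: the target is taken as drawn in the SMILES, an achiral acid with both chain olefins E; "homofarnesyl" means (3E,7E)-4,8,12-trimethyltrideca-3,7,11-trien-1-yl, and equivalents are planning values.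

**Route**

Step 1
Reactants: 1 (2E,6E)-farnesol
Product: 2 (2E,6E)-farnesal
Conditions: TEMPO (10 mol %), PhI(OAc)2, MeCN–pH 7 buffer, 0 °C to rt
Reagents that add atoms: none
Why: The TEMPO/oxoammonium oxidation of a primary allylic alcohol stops at the enal under buffered, near-neutral conditions and is known to leave the 2,3-olefin geometry of geraniol-type substrates intact.

Step 2
Reactants: 2 (2E,6E)-farnesal
Product: 3 (3E,7E)-4,8,12-trimethyltrideca-1,3,7,11-tetraene
Conditions: Ph3PCH3Br, n-BuLi, THF, 0 °C; then 2, 0 °C to rt
Reagents that add atoms: methyltriphenylphosphonium bromide, C[P+](c1ccccc1)(c1ccccc1)c1ccccc1.[Br-]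
Why: Wittig methylenation with the non-stabilised ylide adds the terminal CH2 by fast 1,2-addition to the enal, as established for geranial, so the 3E olefin is not touched.

Step 3
Reactants: 3 (3E,7E)-4,8,12-trimethyltrideca-1,3,7,11-tetraene
Product: 5 (3E,7E)-homofarnesol [(3E,7E)-4,8,12-trimethyltrideca-3,7,11-trien-1-ol], via B-homofarnesyl-9-BBN 4 (not isolated)
Conditions: 9-BBN (1.05 equiv), THF, 0 °C to rt; then NaOH (3 M), H2O2 (30 %), 0 °C to rt
Reagents that add atoms: hydrogen peroxide, OO
Why: In this hydroboration–oxidation the bulky dialkylborane adds anti-Markovnikov to the only monosubstituted olefin, the diene terminus, much faster than to the three trisubstituted olefins, and oxidation of the C–B bond gives the primary homoallylic alcohol.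

Step 4
Reactants: 5 (3E,7E)-homofarnesol
Product: 6 (3E,7E)-1-bromo-4,8,12-trimethyltrideca-3,7,11-triene (homofarnesyl bromide)
Conditions: CBr4, PPh3, CH2Cl2, 0 °C
Reagents that add atoms: carbon tetrabromide, BrC(Br)(Br)Br
Why: In the Appel reaction bromide displaces the primary alkoxyphosphonium ion by SN2 under neutral conditions that do not protonate the trisubstituted olefins.

Step 5
Reactants: 6 homofarnesyl bromide
Product: 7 (3E,7E)-homofarnesylmagnesium bromide (titrated solution in Et2O)
Conditions: Mg turnings (activated with a crystal of I2), Et2O, rt to gentle reflux; used the same day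
Reagents that add atoms: magnesium, [Mg]
Why: Grignard formation by insertion of magnesium into the primary C–Br bond is routine for homoallylic bromides, and the homoallyl-to-cyclopropylcarbinyl rearrangement that could erode the 3E geometry is slow at room temperature.

Step 6
Reactants: 8 5-bromosalicylaldehyde
Product: 9 4-bromo-2-formylphenyl tert-butyl carbonate
Conditions: Boc2O, DIPEA, DMAP (5 mol %), THF, rt
Reagents that add atoms: di-tert-butyl dicarbonate, CC(C)(C)OC(=O)OC(=O)OC(C)(C)C
Why: DMAP-catalysed O-acylation converts the phenol into its tert-butyl carbonate, the only nucleophilic site in the molecule.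

Step 7
Reactants: 9 4-bromo-2-formylphenyl tert-butyl carbonate
Product: 10 tert-butyl 4-bromo-2-(hydroxymethyl)phenyl carbonate
Conditions: BH3·THF, THF, 0 °C; then pH 7 buffer
Reagents that add atoms: none
Why: Borane reduction of the aldehyde passes through a neutral alkoxyborane and not a free alkoxide, so the Boc group stays on the phenolic oxygen, whereas an anionic hydride donor could trigger Boc migration and early quinone methide release; the aryl carbonate and the C–Br bond are inert to borane at 0 °C.

Step 8
Reactants: 7 (3E,7E)-homofarnesylmagnesium bromide; 10 tert-butyl 4-bromo-2-(hydroxymethyl)phenyl carbonate; 11 propargyl alcohol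
Product: 16 4-bromo-2-[(2Z,6E,10E)-3-(hydroxymethyl)-7,11,15-trimethylhexadeca-2,6,10,14-tetraen-1-yl]phenol, via chloromagnesium propargyl alkoxide 12 (not isolated), via oxamagnesacycle 13 (not isolated), via chloromagnesium benzylic alkoxide 14 (not isolated), via ortho-quinone methide 15 (not isolated)
Conditions: 11 (1.3 equiv), MeMgCl (1.3 equiv), THF, 0 °C; CuI (10 mol %), 7 (1.0 equiv), Et2O–THF, 0 °C to rt; then 10 (0.9 equiv) premixed with MeMgCl (0.9 equiv) in THF at −78 °C, −78 °C to rt; aq NH4Cl
Reagents that add atoms: none
Why: MeMgCl turns 11 into alkoxide 12, and CuI-catalysed carbometalation then delivers the homofarnesyl group of 7 to the internal alkyne carbon (C3–C1′ bond) and magnesium to the terminal carbon anti to it, the metal being clamped by the alkoxide in the five-membered oxamagnesacycle 13 so that the metal-bearing carbon C4 lies cis to the CH2O carbon C2. Alkoxide 14, inert at −78 °C, shifts its Boc group to the benzylic oxygen on warming and expels tert-butyl carbonate to release ortho-quinone methide 15 gradually, whose exocyclic CH2 is attacked by the alkenyl–magnesium bond of 13 with retention of geometry (C4–C5 bond), rearomatisation to the phenoxide being the driving force. The closest known reaction types are the copper-catalysed anti-carbomagnesiation of propargylic alcohols with electrophilic trapping of the chelate and the 1,4-addition of alkenyl Grignard reagents to ortho-quinone methides released from O-Boc salicyl alcohols, run here one after the other in one flask. No ring is closed and no stereocentre is formed; the only stereochemical element, the C3=C4 geometry, is dictated by the chelate. The step needs regioselective anti addition (alkyl to C3, metal to C4), which alkoxide-directed chelation enforces, and capture of 15 by the C–Mg bond instead of protonation or alkyl-Grignard addition, which is secured by removing both hydroxyl protons beforehand with sacrificial MeMgCl and by keeping 12 in slight excess so that no 7 remains when 14 is added. The aryl bromide and the carbonate are not attacked by Grignard reagents at these temperatures.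

Step 9
Reactants: 16 4-bromo-2-[(2Z,6E,10E)-3-(hydroxymethyl)-7,11,15-trimethylhexadeca-2,6,10,14-tetraen-1-yl]phenol
Product: 17 7-bromo-3-[(3E,7E)-4,8,12-trimethyltrideca-3,7,11-trien-1-yl]-2,5-dihydro-1-benzoxepine
Conditions: PPh3, DIAD, THF (0.01 M), 0 °C to rt
Reagents that add atoms: none
Why: In this intramolecular Mitsunobu etherification the acidic bromophenol displaces the primary allylic oxyphosphonium ion by SN2 (7-exo-tet closure of O1–C2), the cis olefin holding the two ends together, as precedented for 3-alkyl-2,5-dihydro-1-benzoxepines.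

Step 10
Reactants: 17 7-bromo-3-[(3E,7E)-4,8,12-trimethyltrideca-3,7,11-trien-1-yl]-2,5-dihydro-1-benzoxepine
Product: 19 3-[(3E,7E)-4,8,12-trimethyltrideca-3,7,11-trien-1-yl]-2,5-dihydro-1-benzoxepine-7-carboxylic acid (the target), via aryllithium 18 (not isolated)
Conditions: t-BuLi (2.1 equiv), THF, −78 °C; CO2 (gas), −78 °C to rt; aq HCl (1 M)
Reagents that add atoms: carbon dioxide, O=C=O
Why: Bromine–lithium exchange at −78 °C is much faster than deprotonation of the allylic and benzylic CH2 groups, and carboxylation of the aryllithium followed by acidification gives the benzoic acid.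

**Compound list**
1 | (2E,6E)-farnesol | OC/C=C(C)/CC/C=C(C)/CCC=C(C)C | starting material
2 | (2E,6E)-farnesal | O=C/C=C(C)/CC/C=C(C)/CCC=C(C)C | intermediate
3 | (3E,7E)-4,8,12-trimethyltrideca-1,3,7,11-tetraene | C=C/C=C(C)/CC/C=C(C)/CCC=C(C)C | intermediate
4 | 9-[(3E,7E)-4,8,12-trimethyltrideca-3,7,11-trien-1-yl]-9-borabicyclo[3.3.1]nonane (B-homofarnesyl-9-BBN) | CC(C)=CCC/C(C)=C/CC/C(C)=C/CCB1C2CCCC1CCC2 | intermediate
5 | (3E,7E)-4,8,12-trimethyltrideca-3,7,11-trien-1-ol (homofarnesol) | OCC/C=C(C)/CC/C=C(C)/CCC=C(C)C | intermediate
6 | (3E,7E)-1-bromo-4,8,12-trimethyltrideca-3,7,11-triene (homofarnesyl bromide) | BrCC/C=C(C)/CC/C=C(C)/CCC=C(C)C | intermediate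
7 | (3E,7E)-homofarnesylmagnesium bromide | Br[Mg]CC/C=C(C)/CC/C=C(C)/CCC=C(C)C | intermediate
8 | 5-bromosalicylaldehyde | O=Cc1cc(Br)ccc1O | starting material
9 | 4-bromo-2-formylphenyl tert-butyl carbonate | CC(C)(C)OC(=O)Oc1ccc(Br)cc1C=O | intermediate
10 | tert-butyl 4-bromo-2-(hydroxymethyl)phenyl carbonate | CC(C)(C)OC(=O)Oc1ccc(Br)cc1CO | intermediate
11 | propargyl alcohol | C#CCO | starting material
12 | chloromagnesium prop-2-yn-1-olate | C#CCO[Mg]Cl | intermediate
13 | 4-[(3E,7E)-4,8,12-trimethyltrideca-3,7,11-trien-1-yl]-2,5-dihydro-1,2-oxamagnesole (five-membered O–Mg–C chelate) | CC(C)=CCC/C(C)=C/CC/C(C)=C/CCC1=C[Mg]OC1 | intermediate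
14 | chloromagnesium [5-bromo-2-(tert-butoxycarbonyloxy)phenyl]methanolate | CC(C)(C)OC(=O)Oc1ccc(Br)cc1CO[Mg]Cl | intermediate
15 | 4-bromo-6-methylidenecyclohexa-2,4-dien-1-one (ortho-quinone methide) | C=C1C=C(Br)C=CC1=O | intermediate
16 | 4-bromo-2-[(2Z,6E,10E)-3-(hydroxymethyl)-7,11,15-trimethylhexadeca-2,6,10,14-tetraen-1-yl]phenol | Oc1ccc(Br)cc1C/C=C(\CO)CC/C=C(C)/CC/C=C(C)/CCC=C(C)C | intermediate
17 | 7-bromo-3-[(3E,7E)-4,8,12-trimethyltrideca-3,7,11-trien-1-yl]-2,5-dihydro-1-benzoxepine | CC(C)=CCC/C(C)=C/CC/C(C)=C/CCC1=CCc2cc(Br)ccc2OC1 | intermediate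
18 | {3-[(3E,7E)-4,8,12-trimethyltrideca-3,7,11-trien-1-yl]-2,5-dihydro-1-benzoxepin-7-yl}lithium | CC(C)=CCC/C(C)=C/CC/C(C)=C/CCC1=CCc2cc([Li])ccc2OC1 | intermediate
19 | 3-[(3E,7E)-4,8,12-trimethyltrideca-3,7,11-trien-1-yl]-2,5-dihydro-1-benzoxepine-7-carboxylic acid (callophycoic acid F as given) | CC(C)=CCC/C(C)=C/CC/C(C)=C/CCC1=CCc2cc(C(=O)O)ccc2OC1 | target

**Step count**
Total: 10 steps. Longest linear sequence: 8 steps (steps 1, 2, 3, 4, 5, 8, 9, 10 from farnesol); the arene branch (steps 6, 7) joins at step 8.

**Steps most likely to fail**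

Risk 1, step 8. The alkenyl–magnesium bond may be protonated before it is captured, by a residual hydroxyl proton or by the acetylenic C–H of unconsumed 12. Carbomagnesiation may stay incomplete, so that remaining alkyl Grignard reagent competes for the quinone methide. The quinone methide may also self-condense if it is released faster than it is trapped. The fallback keeps the carbomagnesiation but replaces the quinone methide capture by a palladium-catalysed sp2–sp3 coupling. It sets out from oxamagnesacycle 13 (made from 7 and 11 as in the first half of step 8) and from aldehyde 8, and comes back to the route at 16.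
- 13 is quenched with I2 (THF, −78 to 0 °C), the standard trapping of such chelates, to give (2Z)-3-iodo-2-[(3E,7E)-4,8,12-trimethyltrideca-3,7,11-trien-1-yl]prop-2-en-1-ol F1 with iodine cis to CH2OH.
- Separately, 8 is silylated (TIPSCl, imidazole, DMF) to 5-bromo-2-(triisopropylsilyloxy)benzaldehyde F2 and reduced (BH3·THF, 0 °C, which avoids silyl migration) to [5-bromo-2-(triisopropylsilyloxy)phenyl]methanol F3.
- F3 is converted (MsCl, Et3N, CH2Cl2; LiCl, DMF) into [4-bromo-2-(chloromethyl)phenoxy]triisopropylsilane F4, and zinc insertion (Zn dust, LiCl, THF, rt, conditions under which the aryl bromide does not react) gives 5-bromo-2-(triisopropylsilyloxy)benzylzinc chloride F5.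
- Negishi coupling of F1 with an excess of F5 (Pd(PPh3)4, THF, rt) should proceed with retention of olefin geometry, because zerovalent palladium inserts into the vinyl C–I bond far faster than into the electron-rich aryl C–Br bonds and the free hydroxyl is tolerated by the weakly basic benzylic zinc reagent. It gives (2Z)-4-[5-bromo-2-(triisopropylsilyloxy)phenyl]-2-[(3E,7E)-4,8,12-trimethyltrideca-3,7,11-trien-1-yl]but-2-en-1-ol F6.
- TBAF (THF, 0 °C) then frees the phenol to give 16.

Risk 2, step 9. The phenoxide may attack the activated allyl unit at C4 in SN2′ fashion and close a five-membered ring, the activated alcohol may etherify intermolecularly to oligomers, or it may eliminate to a diene. The fallback separates activation from ring closure; it sets out from 16 and comes back at 17. Appel bromination (CBr4, PPh3, CH2Cl2, −20 °C), which substitutes the allylic alcohol but not the phenol, gives 4-bromo-2-[(2Z,6E,10E)-3-(bromomethyl)-7,11,15-trimethylhexadeca-2,6,10,14-tetraen-1-yl]phenol F7. Slow addition of F7 to Cs2CO3 in MeCN at high dilution and rt closes the oxepine by intramolecular Williamson etherification at the primary allylic carbon to give 17.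

Risk 3, step 10. The organolithium may remove a proton from the doubly activated C5 methylene, after which the allyl anion can expel the phenoxide by β-elimination (ring opening) or the olefin can migrate on reprotonation. The fallback avoids strongly basic organometallics; it sets out from 17 and comes back at 19. Palladium-catalysed methoxycarbonylation (Pd(OAc)2, Xantphos, CO at 1 atm, MeOH, Et3N, toluene, 70 °C) gives methyl 3-[(3E,7E)-4,8,12-trimethyltrideca-3,7,11-trien-1-yl]-2,5-dihydro-1-benzoxepine-7-carboxylate F8, and saponification (LiOH, THF–MeOH–H2O, rt; then dilute HCl) gives 19.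

**Further compounds**
F1 | step 8 | (2Z)-3-iodo-2-[(3E,7E)-4,8,12-trimethyltrideca-3,7,11-trien-1-yl]prop-2-en-1-ol | I/C=C(\CO)CC/C=C(C)/CC/C=C(C)/CCC=C(C)C
F2 | step 8 | 5-bromo-2-(triisopropylsilyloxy)benzaldehyde | CC(C)[Si](Oc1ccc(Br)cc1C=O)(C(C)C)C(C)C
F3 | step 8 | [5-bromo-2-(triisopropylsilyloxy)phenyl]methanol | CC(C)[Si](Oc1ccc(Br)cc1CO)(C(C)C)C(C)C
F4 | step 8 | [4-bromo-2-(chloromethyl)phenoxy]triisopropylsilane | CC(C)[Si](Oc1ccc(Br)cc1CCl)(C(C)C)C(C)C
F5 | step 8 | 5-bromo-2-(triisopropylsilyloxy)benzylzinc chloride | CC(C)[Si](Oc1ccc(Br)cc1C[Zn]Cl)(C(C)C)C(C)C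
F6 | step 8 | (2Z)-4-[5-bromo-2-(triisopropylsilyloxy)phenyl]-2-[(3E,7E)-4,8,12-trimethyltrideca-3,7,11-trien-1-yl]but-2-en-1-ol | CC(C)[Si](Oc1ccc(Br)cc1C/C=C(\CO)CC/C=C(C)/CC/C=C(C)/CCC=C(C)C)(C(C)C)C(C)C
F7 | step 9 | 4-bromo-2-[(2Z,6E,10E)-3-(bromomethyl)-7,11,15-trimethylhexadeca-2,6,10,14-tetraen-1-yl]phenol | Oc1ccc(Br)cc1C/C=C(\CBr)CC/C=C(C)/CC/C=C(C)/CCC=C(C)C
F8 | step 10 | methyl 3-[(3E,7E)-4,8,12-trimethyltrideca-3,7,11-trien-1-yl]-2,5-dihydro-1-benzoxepine-7-carboxylate | COC(=O)c1ccc2OCC(CC/C=C(C)/CC/C=C(C)/CCC=C(C)C)=CCc2c1
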